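Numbering: ring A = C1–C5 and C10 (methylene C11 on C4); ring B = C5–C10 (methyls on C5, C8, C9; arylmethyl on C9). Enabling feature: quaternary C5 bears a methyl and is bonded to C4, the carbon of the exocyclic C4=C11 methylene.
Cuts (retrosynthetic order): phenol O–MOM; C4–C5 (a C5 radical from H-atom transfer to a ring-B C5=CH2 closes ring A onto a C4≡C11 alkyne); aryl C–CO2Me (from Ar–Br); C5=CH2; C1–C2; C10–C1; C9–CH2Ar; C9–CH3.
Forward: ring B is bought as (S)-4-methylcyclohexenone; the C9 methyl, the arylmethyl group, C1, the C2–C4/C11 butynyl unit, the C5 methylene and the ester carbon are attached in that order; ring A closes last.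
Stereochemistry: C8 from the starting enone; C9 by benzylcopper addition anti to the C8 methyl; C10 by enolate protonation anti to the axial C9 methyl; C5 by chair-like ring closure from the equatorial C10 chain (trans fusion).

Key step: step 12

Assumption: compounds 1, 4 and 13 are taken as catalogue compounds; a bromine stands in for the benzoate carbon until step 10 because a methyl ester would not survive the benzylic Grignard reagent of step 6.

Step 1
Reactants: 1 (S)-4-methylcyclohex-2-en-1-one
Product: 2 trimethyl{[(3R,4S)-3,4-dimethylcyclohex-1-en-1-yl]oxy}silane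
Conditions: Me2CuLi (from MeLi, CuI), TMSCl, THF, −78 °C; Et3N, aq NaHCO3
Reagents that add atoms: lithium dimethylcuprate, [Li+].C[Cu-]C; chlorotrimethylsilane, C[Si](C)(C)Cl
Why: Silyl-accelerated Gilman cuprate 1,4-addition should deliver the methyl group to C9 anti to the C8 methyl (a centre that step 2 removes again) and fix the enolate as its C5=C10 silyl enol ether.

Step 2
Reactants: 2 trimethyl{[(3R,4S)-3,4-dimethylcyclohex-1-en-1-yl]oxy}silane
Product: 3 (S)-3,4-dimethylcyclohex-2-en-1-one
Conditions: Pd(OAc)2 (10 mol %), O2 (1 atm), DMSO, rt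
Reagents that add atoms: none
Why: Saegusa–Ito oxidation: the palladium enolate can lose a β-hydrogen only from C9, so the C9=C10 enone should form while the C8 stereocentre, which is not involved, keeps its S configuration.

Step 3
Reactants: 4 5-bromo-2-hydroxy-3-methoxybenzaldehyde
Product: 5 5-bromo-3-methoxy-2-(methoxymethoxy)benzaldehyde
Conditions: MOMCl, i-Pr2NEt, CH2Cl2, 0 °C → rt
Reagents that add atoms: chloromethyl methyl ether, COCCl
Why: O-alkylation of the phenol with an α-chloro ether (Williamson type) should give an acetal that tolerates the Grignard, organolithium, ylide and iron-hydride steps ahead.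

Step 4
Reactants: 5 5-bromo-3-methoxy-2-(methoxymethoxy)benzaldehyde
Product: 6 [5-bromo-3-methoxy-2-(methoxymethoxy)phenyl]methanol
Conditions: NaBH4, MeOH, 0 °C
Reagents that add atoms: none
Why: Borohydride reduction of an aryl aldehyde, to which the aryl bromide and the acetal are inert.

Step 5
Reactants: 6 [5-bromo-3-methoxy-2-(methoxymethoxy)phenyl]methanol
Product: 7 5-bromo-1-(chloromethyl)-3-methoxy-2-(methoxymethoxy)benzene
Conditions: PPh3, NCS, CH2Cl2, 0 °C → rt
Reagents that add atoms: N-chlorosuccinimide, O=C1CCC(=O)N1Cl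
Why: Appel-type chlorination through the alkoxyphosphonium salt runs under neutral conditions, so the acid-labile MOM ether next to the benzylic carbon should survive.

Step 6
Reactants: 7 5-bromo-1-(chloromethyl)-3-methoxy-2-(methoxymethoxy)benzene; 3 (S)-3,4-dimethylcyclohex-2-en-1-one
Product: 9 {[(3R,4S)-3-{[5-bromo-3-methoxy-2-(methoxymethoxy)phenyl]methyl}-3,4-dimethylcyclohex-1-en-1-yl]oxy}trimethylsilane, via benzylmagnesium chloride 8 (not isolated)
Conditions: 7, Mg, Et2O, 0 °C; then 3, CuBr·SMe2 (10 mol %), TMSCl, HMPA, THF, −78 °C; Et3N, aq NaHCO3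
Reagents that add atoms: chlorotrimethylsilane, C[Si](C)(C)Cl
Why: Magnesium should insert into the benzylic C–Cl bond well before the aryl C–Br bond, and the copper-catalysed, chlorosilane-accelerated conjugate addition of the Grignard reagent to the β,β-disubstituted enone should build quaternary C9 with the arylmethyl group entering anti to the C8 methyl (the usual trans addition to 4-substituted cyclohexenones), the silyl enol ether recording the enolate position at C5=C10.

Step 7
Reactants: 9 {[(3R,4S)-3-{[5-bromo-3-methoxy-2-(methoxymethoxy)phenyl]methyl}-3,4-dimethylcyclohex-1-en-1-yl]oxy}trimethylsilane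
Product: 12 (3R,4S)-3-{[5-bromo-3-methoxy-2-(methoxymethoxy)phenyl]methyl}-3,4-dimethyl-2-methylidenecyclohexan-1-one, via Mannich base 10 (not isolated), via trimethylammonium iodide 11 (not isolated)
Conditions: CH2=NMe2+ Cl−, CH2Cl2, 0 °C → rt; aq NaHCO3; MeI, THF, rt; DBU, rt
Reagents that add atoms: N,N-dimethylmethylideneammonium chloride, C=[N+](C)C.[Cl-]
Why: The Mannich reaction of a silyl enol ether with a preformed iminium salt is regiospecific for C10, and Hofmann-type elimination of the methiodide should give the C10=C1 enone; the C10 centre of 10 and 11 (aminomethyl group expected anti to the axial C9 methyl) disappears in the elimination.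

Step 8
Reactants: 12 (3R,4S)-3-{[5-bromo-3-methoxy-2-(methoxymethoxy)phenyl]methyl}-3,4-dimethyl-2-methylidenecyclohexan-1-one; 13 (4-bromobut-1-yn-1-yl)trimethylsilane
Product: 16 (2S,3R,4S)-3-{[5-bromo-3-methoxy-2-(methoxymethoxy)phenyl]methyl}-3,4-dimethyl-2-[5-(trimethylsilyl)pent-4-yn-1-yl]cyclohexan-1-one, via butynylmagnesium bromide 14 (not isolated), via magnesium enolate 15 (not isolated)
Conditions: 13, Mg, THF; then CuBr·SMe2 (20 mol %), 12, THF, −78 °C; 2,6-di-tert-butyl-4-methylphenol, −78 °C; aq NH4Cl
Reagents that add atoms: none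
Why: Copper-catalysed 1,4-addition of the Grignard reagent to the unhindered exocyclic enone joins C1 to C2, and kinetic protonation of enolate 15 by the bulky phenol from the face opposite the axial C9 methyl should place H10 cis to the arylmethyl group, which is also the epimer expected at equilibrium (chain, arylmethyl group and C8 methyl all equatorial); a carbon electrophile would enter from that same face, which is why the chain is attached before the hydrogen.

Step 9
Reactants: 16 (2S,3R,4S)-3-{[5-bromo-3-methoxy-2-(methoxymethoxy)phenyl]methyl}-3,4-dimethyl-2-[5-(trimethylsilyl)pent-4-yn-1-yl]cyclohexan-1-one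
Product: 17 {5-[(1R,2R,3S)-2-{[5-bromo-3-methoxy-2-(methoxymethoxy)phenyl]methyl}-2,3-dimethyl-6-methylidenecyclohexyl]pent-1-yn-1-yl}trimethylsilane
Conditions: Ph3PCH3Br, KOt-Bu, THF, 0 °C → rt
Reagents that add atoms: methyltriphenylphosphonium bromide, C[P+](c1ccccc1)(c1ccccc1)c1ccccc1.[Br-]
Why: Wittig methylenation with the non-stabilised ylide should turn the hindered C5 ketone into the 1,1-disubstituted alkene needed for hydrogen-atom transfer; no ester is present yet, the aryl bromide and the silylalkyne are inert to the ylide, and C10 already has its preferred configuration.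

Step 10
Reactants: 17 {5-[(1R,2R,3S)-2-{[5-bromo-3-methoxy-2-(methoxymethoxy)phenyl]methyl}-2,3-dimethyl-6-methylidenecyclohexyl]pent-1-yn-1-yl}trimethylsilane
Product: 19 methyl 3-({(1R,2R,6S)-1,6-dimethyl-3-methylidene-2-[5-(trimethylsilyl)pent-4-yn-1-yl]cyclohexyl}methyl)-5-methoxy-4-(methoxymethoxy)benzoate, via aryllithium 18 (not isolated)
Conditions: t-BuLi (2.1 equiv), THF, −78 °C; ClCO2Me (3 equiv), −78 °C → rt
Reagents that add atoms: methyl chloroformate, COC(=O)Cl
Why: Bromine–lithium exchange is faster at −78 °C than any deprotonation, and acylation of the aryllithium with excess chloroformate should give the methyl benzoate, the silyl cap keeping the alkyne C–H away from the base.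

Step 11
Reactants: 19 methyl 3-({(1R,2R,6S)-1,6-dimethyl-3-methylidene-2-[5-(trimethylsilyl)pent-4-yn-1-yl]cyclohexyl}methyl)-5-methoxy-4-(methoxymethoxy)benzoate
Product: 20 methyl 3-{[(1R,2R,6S)-1,6-dimethyl-3-methylidene-2-(pent-4-yn-1-yl)cyclohexyl]methyl}-5-methoxy-4-(methoxymethoxy)benzoate
Conditions: K2CO3, MeOH, rt
Reagents that add atoms: none
Why: Methoxide-mediated protodesilylation of the alkynylsilane; methanolysis of the methyl ester is degenerate and the MOM ether is stable to base.

Step 12
Reactants: 20 methyl 3-{[(1R,2R,6S)-1,6-dimethyl-3-methylidene-2-(pent-4-yn-1-yl)cyclohexyl]methyl}-5-methoxy-4-(methoxymethoxy)benzoate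
Product: 23 methyl 3-methoxy-4-(methoxymethoxy)-5-{[(1R,2S,4aS,8aS)-1,2,4a-trimethyl-5-methylidenedecahydronaphthalen-1-yl]methyl}benzoate, via tertiary C5 radical 21 (not isolated), via C11 vinyl radical 22 (not isolated)
Conditions: Fe(acac)3 (30 mol %), PhSiH3 (3 equiv), EtOH, 60 °C, degassed, 0.01 M
Reagents that add atoms: none
Why: An iron hydride generated from Fe(acac)3 and PhSiH3 transfers a hydrogen atom to the terminal carbon of the C5 methylene (Markovnikov metal-hydride hydrogen-atom transfer), which creates the C5 methyl and the tertiary radical 21 in one event; 21 adds to C4 of the alkyne and the vinyl radical 22 is quenched at C11 by hydrogen abstraction from silane or ethanol, or by capture at iron(II) and protonation. The closest known reactions are iron-hydride reductive cyclisations of 1,1-disubstituted alkenes onto tethered ketones, nitriles and electron-poor alkenes and the stannane-mediated closures of tertiary radicals onto terminal alkynes; an unactivated alkyne is the least electrophilic acceptor used in this manifold. Ring A closes in the 6-exo-dig mode, attack at the internal alkyne carbon being the normal course for hept-6-ynyl radicals. C5 is set by a chair-like transition state: ring B is held in the chair with the C8 methyl, the arylmethyl group and the C10 chain equatorial, so the C4–C5 bond forms equatorially and the new methyl ends axial, trans to H10 and syn to the C9 methyl, as in radical polyene cyclisations that pass through tertiary ring radicals to trans-fused rings. The step needs hydrogen-atom transfer to the alkene only (a terminal alkyne would give a high-energy vinyl radical and is left alone), exo rather than endo closure, and ring closure faster than a second hydrogen-atom transfer to 21, which high dilution and the intramolecular acceptor should secure.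

Step 13
Reactants: 23 methyl 3-methoxy-4-(methoxymethoxy)-5-{[(1R,2S,4aS,8aS)-1,2,4a-trimethyl-5-methylidenedecahydronaphthalen-1-yl]methyl}benzoate
Product: 24 polyfibrospongol A, methyl 4-hydroxy-3-methoxy-5-{[(1R,2S,4aS,8aS)-1,2,4a-trimethyl-5-methylidenedecahydronaphthalen-1-yl]methyl}benzoate
Conditions: HCl (1.25 M in MeOH), CH2Cl2, 0 °C → rt
Reagents that add atoms: none
Why: Acid-catalysed acetal exchange with methanol frees the phenol; at this acidity and temperature the C4=C11 alkene should not be protonated, so no stereocentre or double bond is disturbed.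

Compound list
1 | (S)-4-methylcyclohex-2-en-1-one | C[C@H]1CCC(=O)C=C1 | starting material
2 | trimethyl{[(3R,4S)-3,4-dimethylcyclohex-1-en-1-yl]oxy}silane | C[Si](C)(C)OC1=C[C@H](C)[C@@H](C)CC1 | intermediate
3 | (S)-3,4-dimethylcyclohex-2-en-1-one | C[C@H]1CCC(=O)C=C1C | intermediate
4 | 5-bromo-2-hydroxy-3-methoxybenzaldehyde | COc1cc(Br)cc(C=O)c1O | starting material
5 | 5-bromo-3-methoxy-2-(methoxymethoxy)benzaldehyde | COCOc1c(OC)cc(Br)cc1C=O | intermediate
6 | [5-bromo-3-methoxy-2-(methoxymethoxy)phenyl]methanol | COCOc1c(OC)cc(Br)cc1CO | intermediate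
7 | 5-bromo-1-(chloromethyl)-3-methoxy-2-(methoxymethoxy)benzene | COCOc1c(OC)cc(Br)cc1CCl | intermediate
8 | {[5-bromo-3-methoxy-2-(methoxymethoxy)phenyl]methyl}magnesium chloride | COCOc1c(OC)cc(Br)cc1C[Mg]Cl | intermediate
9 | {[(3R,4S)-3-{[5-bromo-3-methoxy-2-(methoxymethoxy)phenyl]methyl}-3,4-dimethylcyclohex-1-en-1-yl]oxy}trimethylsilane | C[Si](C)(C)OC1=C[C@](C)(Cc2cc(Br)cc(OC)c2OCOC)[C@@H](C)CC1 | intermediate
10 | (2S,3R,4S)-3-{[5-bromo-3-methoxy-2-(methoxymethoxy)phenyl]methyl}-2-[(dimethylamino)methyl]-3,4-dimethylcyclohexan-1-one | O=C1[C@H](CN(C)C)[C@](C)(Cc2cc(Br)cc(OC)c2OCOC)[C@@H](C)CC1 | intermediate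
11 | {[(1S,2R,3S)-2-{[5-bromo-3-methoxy-2-(methoxymethoxy)phenyl]methyl}-2,3-dimethyl-6-oxocyclohexyl]methyl}trimethylammonium iodide | O=C1[C@H](C[N+](C)(C)C)[C@](C)(Cc2cc(Br)cc(OC)c2OCOC)[C@@H](C)CC1.[I-] | intermediate
12 | (3R,4S)-3-{[5-bromo-3-methoxy-2-(methoxymethoxy)phenyl]methyl}-3,4-dimethyl-2-methylidenecyclohexan-1-one | O=C1C(=C)[C@](C)(Cc2cc(Br)cc(OC)c2OCOC)[C@@H](C)CC1 | intermediate
13 | (4-bromobut-1-yn-1-yl)trimethylsilane | C[Si](C)(C)C#CCCBr | starting material
14 | [4-(trimethylsilyl)but-3-yn-1-yl]magnesium bromide | C[Si](C)(C)C#CCC[Mg]Br | intermediate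
15 | bromo{[(3R,4S)-3-{[5-bromo-3-methoxy-2-(methoxymethoxy)phenyl]methyl}-3,4-dimethyl-2-[5-(trimethylsilyl)pent-4-yn-1-yl]cyclohex-1-en-1-yl]oxy}magnesium | Br[Mg]OC1=C(CCCC#C[Si](C)(C)C)[C@](C)(Cc2cc(Br)cc(OC)c2OCOC)[C@@H](C)CC1 | intermediate
16 | (2S,3R,4S)-3-{[5-bromo-3-methoxy-2-(methoxymethoxy)phenyl]methyl}-3,4-dimethyl-2-[5-(trimethylsilyl)pent-4-yn-1-yl]cyclohexan-1-one | O=C1[C@@H](CCCC#C[Si](C)(C)C)[C@](C)(Cc2cc(Br)cc(OC)c2OCOC)[C@@H](C)CC1 | intermediate
17 | {5-[(1R,2R,3S)-2-{[5-bromo-3-methoxy-2-(methoxymethoxy)phenyl]methyl}-2,3-dimethyl-6-methylidenecyclohexyl]pent-1-yn-1-yl}trimethylsilane | C=C1[C@@H](CCCC#C[Si](C)(C)C)[C@](C)(Cc2cc(Br)cc(OC)c2OCOC)[C@@H](C)CC1 | intermediate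
18 | aryllithium: 17 with lithium in place of bromine | C=C1[C@@H](CCCC#C[Si](C)(C)C)[C@](C)(Cc2cc([Li])cc(OC)c2OCOC)[C@@H](C)CC1 | intermediate
19 | methyl 3-({(1R,2R,6S)-1,6-dimethyl-3-methylidene-2-[5-(trimethylsilyl)pent-4-yn-1-yl]cyclohexyl}methyl)-5-methoxy-4-(methoxymethoxy)benzoate | C=C1[C@@H](CCCC#C[Si](C)(C)C)[C@](C)(Cc2cc(C(=O)OC)cc(OC)c2OCOC)[C@@H](C)CC1 | intermediate
20 | methyl 3-{[(1R,2R,6S)-1,6-dimethyl-3-methylidene-2-(pent-4-yn-1-yl)cyclohexyl]methyl}-5-methoxy-4-(methoxymethoxy)benzoate | C#CCCC[C@@H]1C(=C)CC[C@H](C)[C@@]1(C)Cc1cc(C(=O)OC)cc(OC)c1OCOC | intermediate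
21 | tertiary radical at C5: 20 after hydrogen-atom addition to the methylene carbon | C#CCCC[C@@H]1[C](C)CC[C@H](C)[C@@]1(C)Cc1cc(C(=O)OC)cc(OC)c1OCOC | intermediate
22 | vinyl radical at C11: 23 lacking one hydrogen on the methylene carbon | [CH]=C1CCC[C@H]2[C@](C)(Cc3cc(C(=O)OC)cc(OC)c3OCOC)[C@@H](C)CC[C@]12C | intermediate
23 | polyfibrospongol A methoxymethyl ether, methyl 3-methoxy-4-(methoxymethoxy)-5-{[(1R,2S,4aS,8aS)-1,2,4a-trimethyl-5-methylidenedecahydronaphthalen-1-yl]methyl}benzoate | C=C1CCC[C@H]2[C@](C)(Cc3cc(C(=O)OC)cc(OC)c3OCOC)[C@@H](C)CC[C@]12C | intermediate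
24 | polyfibrospongol A, methyl 4-hydroxy-3-methoxy-5-{[(1R,2S,4aS,8aS)-1,2,4a-trimethyl-5-methylidenedecahydronaphthalen-1-yl]methyl}benzoate | C=C1CCC[C@H]2[C@](C)(Cc3cc(C(=O)OC)cc(OC)c3O)[C@@H](C)CC[C@]12C | target

Total step count: 13. Longest linear sequence: 11 steps (steps 3–13, from 4).

Steps most likely to fail

Step 12 carries the greatest risk. The tertiary C5 radical may be reduced by a second hydrogen-atom transfer, or return to an alkene isomer, before the slow addition to an unactivated alkyne. The fallback separates radical generation from ring closure. From 20, cobalt-mediated Markovnikov hydrobromination by hydrogen-atom transfer (Co(acac)2, t-BuOOH, Et3SiH, TsBr) should give the tertiary C5 bromide F1. Slow addition of Bu3SnH with AIBN in benzene at 80 °C then runs the classical chain cyclisation of a tertiary radical onto a terminal alkyne, at a stannane concentration low enough for 6-exo-dig closure to win. The vinyl radical takes its hydrogen from the stannane, and the sequence rejoins the route at 23.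

Step 6 comes next. 1,2-Addition, Wurtz coupling of the benzylic Grignard reagent or sluggish attack on the β,β-disubstituted enone may take over. The fallback makes quaternary C9 by enolate alkylation, with the arylmethyl group as the electrophile. Copper-catalysed asymmetric conjugate addition of Me3Al to purchased 2-methylcyclohex-2-en-1-one (chiral phosphoramidite ligand) sets C8. The enolate, activated with MeLi, is alkylated by chloride 7 anti to the new methyl to give the 2-arylmethyl-2,3-dimethylcyclohexanone F2. Wittig methylenation gives the methylenecyclohexane F3, SeO2/t-BuOOH oxidises the only allylic ring CH2 (C5) to the allylic alcohol F4, and Dess–Martin oxidation gives enone 12. The fallback sets out from 7 and rejoins the route at 12.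

Step 8 is third. The enolate may be protonated with poor facial selectivity, or the Grignard reagent may add 1,2 to the carbonyl. The fallback replaces the polar addition by a radical one (Giese reaction): 12, (4-iodobut-1-yn-1-yl)trimethylsilane, Bu3SnH and Et3B/air at low temperature. The C10 α-keto radical then takes its hydrogen from the bulky stannane on the face away from the axial C9 methyl. The fallback sets out from 12 and rejoins the route at 16 without any new compound.

Further compounds
F1 | step 12 | methyl 3-{[(1R,2S,6S)-3-bromo-1,3,6-trimethyl-2-(pent-4-yn-1-yl)cyclohexyl]methyl}-5-methoxy-4-(methoxymethoxy)benzoate (both C3 epimers) | C#CCCC[C@@H]1C(C)(Br)CC[C@H](C)[C@@]1(C)Cc1cc(C(=O)OC)cc(OC)c1OCOC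
F2 | step 6 | (2R,3S)-2-{[5-bromo-3-methoxy-2-(methoxymethoxy)phenyl]methyl}-2,3-dimethylcyclohexan-1-one | O=C1CCC[C@H](C)[C@@]1(C)Cc1cc(Br)cc(OC)c1OCOC
F3 | step 6 | 5-bromo-1-{[(1R,2S)-1,2-dimethyl-6-methylidenecyclohexyl]methyl}-3-methoxy-2-(methoxymethoxy)benzene | C=C1CCC[C@H](C)[C@@]1(C)Cc1cc(Br)cc(OC)c1OCOC
F4 | step 6 | (3R,4S)-3-{[5-bromo-3-methoxy-2-(methoxymethoxy)phenyl]methyl}-3,4-dimethyl-2-methylidenecyclohexan-1-ol (both C1 epimers) | C=C1C(O)CC[C@H](C)[C@@]1(C)Cc1cc(Br)cc(OC)c1OCOC
F0 | step 8 | none | none
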